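**Strategy.** Everything rests on the ring-fusion bond C1–C5 (daucane numbering), shared by the cyclopentane (C1–C5) and the cycloheptene (C1, C5–C10). It is made by a pinacol-type 1,2-shift in a cis-decalin: the angular, methyl-bearing C1 migrates from the carbinol carbon C6 to the mesylate-bearing C5. In one operation this contracts six-membered ring A to the cyclopentane, expands ring B to the seven-membered ring, sets C5 and unveils the C6 ketone. It exploits the C6 oxygen that flanks the C5–H/C1 quaternary fusion. The precursor, a cis-diol monomesylate, comes from a Diels–Alder adduct of thymoquinone, whose methyl and isopropyl carbons become C1 and C4.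

Key step: step 11

Remark on numbering: the ten ring carbons keep their daucane numbers in every intermediate. In the decalins ring A is C1–C2–C3–C4–C5–C6 and ring B is C1–C6–C7–C8–C9–C10 (fusion bond C1–C6). In the hydroazulenes ring A is C1–C5 and ring B is C1, C5–C10. β is the face of the C1 methyl group.

The BINOL antipode in step 2 is the one that gives the enantiomer of 4 that is drawn.

Step 1
Reactants: 1 3-methylbut-2-enal
Product: 2 (E)-1-(tert-butyldimethylsilyloxy)-3-methylbuta-1,3-diene
Conditions: TBSOTf, Et3N, Et2O, 0 °C to rt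
Reagents that add atoms: tert-butyldimethylsilyl triflate CC(C)(C)[Si](C)(C)OS(=O)(=O)C(F)(F)F
Why: O-silylation of the enal with γ-deprotonation (silyl dienol ether formation) should give the conjugated (E)-siloxydiene.

Step 2
Reactants: 2 (E)-1-(tert-butyldimethylsilyloxy)-3-methylbuta-1,3-diene; 3 thymoquinone
Product: 4 cis-fused Diels–Alder adduct, 10α-(TBSO)-4-isopropyl-1β,8-dimethylbicyclo[4.4.0]deca-3,8-diene-2,5-dione (6β-H)
Conditions: BINOL (20 mol%, one enantiomer), TiCl2(OiPr)2 (20 mol%), 4 Å molecular sieves, CH2Cl2/toluene, −30 °C to rt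
Reagents that add atoms: none
Why: Lewis-acid-catalysed asymmetric Diels–Alder reaction in which the nucleophilic CH2 terminus of the diene bonds to the unsubstituted C6 of the less hindered, methyl-bearing quinone double bond and the siloxy carbon to C1, endo addition places C1–Me and C6–H cis and C10–OTBS trans to the methyl, and the chiral titanium–BINOL complex selects the quinone face, so that C1, C6 and C10 are set.

Step 3
Reactants: 4 cis-fused Diels–Alder adduct
Product: 5 3β,4β-epoxide of 4 (epoxy dione)
Conditions: H2O2 (30% aq.), Na2CO3 (0.3 equiv), THF/H2O, 0 °C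
Reagents that add atoms: hydrogen peroxide OO
Why: Weitz–Scheffer (nucleophilic) epoxidation touches only the electron-poor C3=C4 enedione double bond and should occur on the convex β face of the cis-fused adduct, which fixes the C4 oxygen β.

Step 4
Reactants: 5 3β,4β-epoxy dione
Product: 7 C5=C6 enol triflate of 5, via potassium enolate 6 (not isolated)
Conditions: KN(SiMe3)2, THF, −78 °C; then PhNTf2, −78 to 0 °C
Reagents that add atoms: N-phenyl-bis(trifluoromethanesulfonimide) O=S(=O)(N(c1ccccc1)S(=O)(=O)C(F)(F)F)C(F)(F)F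
Why: enolate O-triflation, in which C6–H is the only enolisable position (C1 is quaternary, C3 is an epoxide carbon), so that the C5 ketone alone becomes the enol triflate and the two carbonyls are told apart.

Step 5
Reactants: 7 enol triflate
Product: 8 β-hydroxy ketone, 4β-hydroxy-4α-isopropyl-2-oxo with C3 methylene and the C5=C6 enol triflate
Conditions: SmI2 (2.2 equiv), MeOH, THF, −90 °C
Reagents that add atoms: none
Why: samarium diiodide reduction of an α,β-epoxy ketone cleaves the C3–O bond α to the only ketone (C2) and should leave the tertiary C4–OH with its β configuration.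

Step 6
Reactants: 8 β-hydroxy ketone
Product: 9 2α,4β-diol
Conditions: Me4NBH(OAc)3, MeCN/AcOH, −30 °C
Reagents that add atoms: none
Why: hydroxyl-directed Evans–Saksena reduction, in which hydride is delivered from the C4–O-bound borohydride to the β face of C2, should give the 1,3-anti diol with C2–OH α.

Step 7
Reactants: 9 2α,4β-diol
Product: 10 2α-TBS ether of 9
Conditions: TBSOTf (1.1 equiv), 2,6-lutidine, CH2Cl2, −78 °C
Reagents that add atoms: tert-butyldimethylsilyl triflate CC(C)(C)[Si](C)(C)OS(=O)(=O)C(F)(F)F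
Why: silyl ether formation is much faster at the secondary C2 hydroxyl than at the hindered tertiary C4 hydroxyl, which has to stay free to direct step 9.

Step 8
Reactants: 10 2α-TBS ether
Product: 11 allylic alcohol, 2α,10α-bis(TBSO)-4β-hydroxy-Δ5(6),Δ8-diene
Conditions: Pd(OAc)2 (5 mol%), PPh3, HCO2H, Bu3N, DMF, 60 °C
Reagents that add atoms: none
Why: palladium-catalysed formate hydrogenolysis of the enol triflate should give the C5=C6 alkene without touching the silyl ethers or the tertiary alcohol.

Step 9
Reactants: 11 allylic alcohol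
Product: 13 all-cis 4β,5β,6β-triol (cis-decalin), via osmate ester 12 (not isolated)
Conditions: OsO4 (1.05 equiv), TMEDA, CH2Cl2, −78 °C; then aq. Na2SO3, THF, 50 °C
Reagents that add atoms: osmium tetroxide O=[Os](=O)(=O)=O
Why: hydroxyl-directed dihydroxylation, in which the OsO4·TMEDA complex is hydrogen-bonded to the pseudoaxial C4–OH, should add to the β face of the adjacent C5=C6 bond faster than to the remote C8=C9 bond and set C5 and C6.

Step 10
Reactants: 13 4β,5β,6β-triol
Product: 14 5β-mesylate of 13
Conditions: MsCl, Et3N, CH2Cl2, −20 °C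
Reagents that add atoms: methanesulfonyl chloride CS(=O)(=O)Cl
Why: sulfonate ester formation (via sulfene) at the only secondary hydroxyl, C5; the two tertiary hydroxyls do not react at low temperature.

Step 11
Reactants: 14 5β-mesylate
Product: 15 trans-fused hydroazulenone, 2α,10α-bis(TBSO)-4β-hydroxydauc-8-en-6-one
Conditions: Et2AlCl (3 equiv), CH2Cl2, −78 to −20 °C; aq. potassium sodium tartrate work-up
Reagents that add atoms: none
Why: organoaluminium-promoted pinacol-type (semipinacol) rearrangement of a β-mesyloxy alcohol, the reaction type long used to turn decalin cis-diol monosulfonates into hydroazulenones: the aluminium alkoxide at C6 pushes while the antiperiplanar C6–C1 bond displaces the equatorial C5 mesylate, so C1 moves from C6 to C5 and C6 becomes the ketone. The new C1–C5 bond closes the cyclopentane (C1–C5) by contraction of ring A and at the same time the seven-membered ring (C1, C5–C10) by one-carbon expansion of ring B. C5 is formed with inversion, so its configuration is dictated by the β-mesylate set in step 9, and C1 migrates with retention, which gives the trans fusion (C5–H α, C1–Me β). The step needs C1 and not C3 to migrate, since the C4–C3 bond is also antiperiplanar to the mesylate: under these cation-like conditions the fully substituted C1 is by far the better migrating group than the C3 methylene, and only its shift relieves the congested pair of fully substituted carbons C1/C6. The preferred chair of the cis-decalin (isopropyl, C2–OTBS and mesylate equatorial) holds the mesylate antiperiplanar to the fusion bond, the cis arrangement of hydroxyls and mesylate excludes epoxide formation, and C5 has no β-hydrogen, so elimination cannot compete.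

Step 12
Reactants: 15 hydroazulenone
Product: 16 6α-alcohol, 2α,10α-bis(TBSO)dauc-8-ene-4β,6α-diol
Conditions: Me4NBH(OAc)3, MeCN/AcOH, −20 °C
Reagents that add atoms: none
Why: hydroxyl-directed Evans–Saksena reduction of the β-hydroxy ketone, with hydride delivered from the C4–O-bound borohydride to the β face of C6, should give the 6α-alcohol (1,3-anti to C4–OH).

Step 13
Reactants: 16 6α-alcohol
Product: 17 6α-(4-methoxybenzoate) of 16
Conditions: 4-MeOC6H4COCl, Et3N, DMAP, CH2Cl2, rt
Reagents that add atoms: 4-methoxybenzoyl chloride COc1ccc(C(=O)Cl)cc1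
Why: DMAP-catalysed esterification of the only secondary hydroxyl; the tertiary C4–OH does not react.

Step 14
Reactants: 17 6α-(4-methoxybenzoate)
Product: 18 2α,4β,10α-triol 6α-(4-methoxybenzoate)
Conditions: HF·pyridine, pyridine/THF, 0 °C to rt
Reagents that add atoms: none
Why: fluoride-mediated silyl ether cleavage removes both TBS groups, while the ester and the tertiary alcohol are stable to buffered HF.

Step 15
Reactants: 18 triol ester
Product: 19 enone, 2α,4β-dihydroxy-10-oxodauc-8-en-6α-yl 4-methoxybenzoate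
Conditions: MnO2 (activated, excess), CH2Cl2, rt
Reagents that add atoms: none
Why: chemoselective allylic oxidation with MnO2 should convert only the allylic C10–OH into the enone and leave the C2 and C4 hydroxyls.

Step 16
Reactants: 19 enone
Product: 20 target, 2α-acetoxy-6α-(4-methoxybenzoyloxy)dauc-8-ene-4β,10β-diol
Conditions: SmI2 (30 mol%), MeCHO (10 equiv), THF, −10 °C
Reagents that add atoms: acetaldehyde CC=O
Why: Evans–Tishchenko reaction, in which the acetaldehyde hemiacetal on C2–O, held with the C10 carbonyl on trivalent samarium, transfers hydride to the α face of C10, should give the C2 acetate and the C10 β-alcohol in one step and thereby invert C10 relative to the cycloadduct.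

**Compound list**

1 | 3-methylbut-2-enal | CC(C)=CC=O | starting material
2 | (E)-1-(tert-butyldimethylsilyloxy)-3-methylbuta-1,3-diene | C=C(C)/C=C/O[Si](C)(C)C(C)(C)C | intermediate
3 | thymoquinone (2-isopropyl-5-methyl-1,4-benzoquinone) | CC1=CC(=O)C(C(C)C)=CC1=O | starting material
4 | cis-fused Diels–Alder adduct, 10α-(TBSO)-4-isopropyl-1β,8-dimethylbicyclo[4.4.0]deca-3,8-diene-2,5-dione (6β-H) | C[C@]12C(=O)C=C(C(C)C)C(=O)[C@H]1CC(C)=C[C@H]2O[Si](C)(C)C(C)(C)C | intermediate
5 | 3β,4β-epoxide of 4 | C[C@]12C(=O)[C@@H]3O[C@]3(C(C)C)C(=O)[C@H]1CC(C)=C[C@H]2O[Si](C)(C)C(C)(C)C | intermediate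
6 | potassium C5=C6 enolate of 5 (not isolated) | C[C@]12C(=O)[C@@H]3O[C@]3(C(C)C)C([O-])=C1CC(C)=C[C@H]2O[Si](C)(C)C(C)(C)C.[K+] | intermediate
7 | C5=C6 enol triflate of 5 | C[C@]12C(=O)[C@@H]3O[C@]3(C(C)C)C(OS(=O)(=O)C(F)(F)F)=C1CC(C)=C[C@H]2O[Si](C)(C)C(C)(C)C | intermediate
8 | β-hydroxy ketone (4β-OH, 4α-isopropyl, 2-oxo, enol triflate) | C[C@]12C(=O)C[C@@](O)(C(C)C)C(OS(=O)(=O)C(F)(F)F)=C1CC(C)=C[C@H]2O[Si](C)(C)C(C)(C)C | intermediate
9 | 2α,4β-diol | C[C@]12[C@@H](O)C[C@@](O)(C(C)C)C(OS(=O)(=O)C(F)(F)F)=C1CC(C)=C[C@H]2O[Si](C)(C)C(C)(C)C | intermediate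
10 | 2α-TBS ether of 9 | C[C@]12[C@@H](O[Si](C)(C)C(C)(C)C)C[C@@](O)(C(C)C)C(OS(=O)(=O)C(F)(F)F)=C1CC(C)=C[C@H]2O[Si](C)(C)C(C)(C)C | intermediate
11 | allylic alcohol, 2α,10α-bis(TBSO)-4β-hydroxy-Δ5(6),Δ8-diene | C[C@]12[C@@H](O[Si](C)(C)C(C)(C)C)C[C@@](O)(C(C)C)C=C1CC(C)=C[C@H]2O[Si](C)(C)C(C)(C)C | intermediate
12 | 5β,6β-osmate ester of 13, hexavalent osmium, TMEDA complex (not isolated) | C[C@]12[C@@H](O[Si](C)(C)C(C)(C)C)C[C@@](O)(C(C)C)[C@@H]3O[Os](=O)(=O)O[C@]13CC(C)=C[C@H]2O[Si](C)(C)C(C)(C)C.CN(C)CCN(C)C | intermediate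
13 | all-cis 4β,5β,6β-triol | C[C@]12[C@@H](O[Si](C)(C)C(C)(C)C)C[C@@](O)(C(C)C)[C@H](O)[C@@]1(O)CC(C)=C[C@H]2O[Si](C)(C)C(C)(C)C | intermediate
14 | 5β-mesylate of 13 | C[C@]12[C@@H](O[Si](C)(C)C(C)(C)C)C[C@@](O)(C(C)C)[C@H](OS(C)(=O)=O)[C@@]1(O)CC(C)=C[C@H]2O[Si](C)(C)C(C)(C)C | intermediate
15 | trans-fused hydroazulenone, 2α,10α-bis(TBSO)-4β-hydroxydauc-8-en-6-one | O=C2CC(C)=C[C@@H](O[Si](C)(C)C(C)(C)C)[C@@]3(C)[C@@H](O[Si](C)(C)C(C)(C)C)C[C@@](O)(C(C)C)[C@H]23 | intermediate
16 | 2α,10α-bis(TBSO)dauc-8-ene-4β,6α-diol | O[C@H]2CC(C)=C[C@@H](O[Si](C)(C)C(C)(C)C)[C@@]3(C)[C@@H](O[Si](C)(C)C(C)(C)C)C[C@@](O)(C(C)C)[C@H]23 | intermediate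
17 | 6α-(4-methoxybenzoate) of 16 | COc1ccc(C(=O)O[C@H]2CC(C)=C[C@@H](O[Si](C)(C)C(C)(C)C)[C@@]3(C)[C@@H](O[Si](C)(C)C(C)(C)C)C[C@@](O)(C(C)C)[C@H]23)cc1 | intermediate
18 | 2α,4β,10α-trihydroxydauc-8-en-6α-yl 4-methoxybenzoate | COc1ccc(C(=O)O[C@H]2CC(C)=C[C@@H](O)[C@@]3(C)[C@@H](O)C[C@@](O)(C(C)C)[C@H]23)cc1 | intermediate
19 | 2α,4β-dihydroxy-10-oxodauc-8-en-6α-yl 4-methoxybenzoate | COc1ccc(C(=O)O[C@H]2CC(C)=CC(=O)[C@@]3(C)[C@@H](O)C[C@@](O)(C(C)C)[C@H]23)cc1 | intermediate
20 | 2α-acetoxy-6α-(4-methoxybenzoyloxy)dauc-8-ene-4β,10β-diol (CNP0261832.1) | COc1ccc(C(=O)O[C@H]2CC(C)=C[C@H](O)[C@@]3(C)[C@@H](OC(C)=O)C[C@@](O)(C(C)C)[C@H]23)cc1 | target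

**Count.** Total steps: 16. Longest linear sequence: 16 steps (1 to 20); thymoquinone 3 enters at step 2.

**Steps most likely to fail**

Step 2. The chiral Lewis acid may discriminate the quinone faces poorly, or bind the other carbonyl, which would erode both the enantiomeric purity and the regiochemistry of the cycloaddition. The fallback sets out from diene 2, uses commercial thymol in place of quinone 3, and comes back at epoxide 5. Oxidative dearomatisation of thymol with PhI(OAc)2 in MeOH should give the quinone monoketal 4,4-dimethoxy-2-isopropyl-5-methylcyclohexa-2,5-dienone F1. Reagent-controlled asymmetric nucleophilic epoxidation of its β-unsubstituted, isopropyl-bearing enone double bond (Ph3COOH, NaN(SiMe3)2, diisopropyl tartrate) should give the epoxy ketal F2. Mild aqueous acid unmasks the epoxyquinone F3. An uncatalysed Diels–Alder reaction of F3 with 2, endo and anti to the epoxide, should then give 5 directly, so that the epoxide and not a catalyst controls the facial course.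

Step 9. Osmylation may occur from the α face or at the C8=C9 bond of ring B, that is, loss of facial and site selectivity on a hindered trisubstituted alkene. The fallback sets out from 11 and comes back at 13; it delivers the two oxygens one after the other by vanadium-catalysed, hydroxyl-directed epoxidations, which touch only double bonds of allylic alcohols. VO(acac)2/tBuOOH should give the 5β,6β-epoxide F4. Diethylaluminium 2,2,6,6-tetramethylpiperidide isomerises it, by removal of a C7 proton (the only β-hydrogen available), to the 5β-alcohol with a C6=C7 double bond F5. A second VO(acac)2/tBuOOH epoxidation, now directed by the C5 hydroxyl, should give the 6β,7β-epoxide F6. LiAlH4 opens F6 at the secondary allylic C7 and returns triol 13.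

Step 11. The C4 alkoxide may drive a competing migration of the C3 methylene, which would contract ring A to an acylcyclopentane instead of giving the hydroazulenone. The fallback sets out from 14 and comes back at 15. The less hindered tertiary C4 hydroxyl is capped first (Et3SiOTf, 2,6-lutidine, −78 °C) to give the C4 triethylsilyl ether of the mesylate F7, so that only the C6 oxygen can push. The same Et2AlCl-promoted shift should give the silylated hydroazulenone F8. Buffered HF·pyridine at 0 °C then removes the triethylsilyl group in the presence of the two TBS ethers and gives 15.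

**Further compounds**

F1 | step 2 | 4,4-dimethoxy-2-isopropyl-5-methylcyclohexa-2,5-dienone | COC1(OC)C=C(C(C)C)C(=O)C=C1C
F2 | step 2 | 2,3-epoxide of F1 (epoxy ketal) | COC1(OC)[C@@H]2O[C@]2(C(C)C)C(=O)C=C1C
F3 | step 2 | 2,3-epoxy-2-isopropyl-5-methylcyclohex-5-ene-1,4-dione (epoxyquinone) | O=C1[C@@H]2O[C@]2(C(C)C)C(=O)C=C1C
F4 | step 9 | 5β,6β-epoxide of 11 | C[C@]12[C@@H](O[Si](C)(C)C(C)(C)C)C[C@@](O)(C(C)C)[C@@H]3O[C@]13CC(C)=C[C@H]2O[Si](C)(C)C(C)(C)C
F5 | step 9 | 4β,5β-diol with C6=C7 and C8=C9 double bonds | C[C@]12[C@@H](O[Si](C)(C)C(C)(C)C)C[C@@](O)(C(C)C)[C@H](O)C1=CC(C)=C[C@H]2O[Si](C)(C)C(C)(C)C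
F6 | step 9 | 6β,7β-epoxide of F5 | C[C@]12[C@@H](O[Si](C)(C)C(C)(C)C)C[C@@](O)(C(C)C)[C@H](O)[C@]13O[C@@H]3C(C)=C[C@H]2O[Si](C)(C)C(C)(C)C
F7 | step 11 | C4 triethylsilyl ether of mesylate 14 | C[C@]12[C@@H](O[Si](C)(C)C(C)(C)C)C[C@@](O[Si](CC)(CC)CC)(C(C)C)[C@H](OS(C)(=O)=O)[C@@]1(O)CC(C)=C[C@H]2O[Si](C)(C)C(C)(C)C
F8 | step 11 | C4 triethylsilyl ether of hydroazulenone 15 | O=C2CC(C)=C[C@@H](O[Si](C)(C)C(C)(C)C)[C@@]3(C)[C@@H](O[Si](C)(C)C(C)(C)C)C[C@@](O[Si](CC)(CC)CC)(C(C)C)[C@H]23
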